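A step in which starting material has to meet partner cannot set the early pace of target in these runs: Monday's run, with twice the partner of Thursday's, read 42.8% at 0.500 min, and Thursday's read 42.9% at 30.0 s.

| flask | starting material | partner | remark | time |
|---|---|---|---|---|
| Thursday's | 14 mM | 16.8 mM | run made earlier |  |
| Tuesday's | 20 mM | 16.8 mM | run made earlier |  |
| Friday's | 31 mM | 16.8 mM | run made earlier |  |
| Monday's | 14 mM | 34 mM | run made earlier |  |
| east | 14 mM | 16.8 mM (fed, over 80 s) | all else is in the flask from the start; the feed brings no volume worth counting | 2.0 min |
| south-east | 14 mM | 16.8 mM | everything together at the start | 2.0 min |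
| north | 14 mM (fed, over 80 s) | 16.8 mM | all else is in the flask from the start; the feed brings no volume worth counting | 2.0 min |

| Thursday's: time / s | Thursday's: target / % | Tuesday's: time / min | Tuesday's: target / % | Friday's: time / min | Friday's: target / % | Monday's: time / min | Monday's: target / % |
|---|---|---|---|---|---|---|---|
| 15.0 | 26.7 | 0.200 | 24.3 | 0.200 | 22.0 | 0.500 | 42.8 |
| 30.0 | 42.9 | 0.333 | 33.3 | 0.333 | 32.3 | 1.00 | 52.7 |
| 40.0 | 49.1 | 0.667 | 49.7 | 0.667 | 42.6 | 1.33 | 54.3 |
| 60.0 | 57.3 | 1.33 | 58.3 | 1.33 | 34.9 | 2.00 | 51.9 |
| 80.0 | 58.2 | 2.50 | 51.0 | 2.50 | 32.4 | 2.50 | 52.4 |

(each reading ± 1 percentage point)

- the analysis behind the earlier runs scatters by 1 percentage point, standard deviation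

- which flask leads in amount of target, in percent of the starting material charged ("all alike" within 1.5 percentage points) (east / south-east / north / all alike)
- how much target is there at the end, in percent of the starting material charged: east
- how much target is there at the end, in percent of the starting material charged: south-east
- how much target is there at the end, in percent of the starting material charged: north

Build the flask up one process at a time, as I reckon it. Take the main step by itself: starting material leaves on a first-order clock, with partner outside the rate-limiting step, and Thursday's first reading puts that clock at 0.0207 s⁻¹. On this clock the timing of partner doesn't enter, so you can set east equal to south-east, and that equality is the zero of my scale. North stands apart from it, since with its starting material fed over 80 s the same clock leaves 21.3% of the charge unconverted at 2.0 min.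

Now add a loss of target: Tuesday's run fell from 58.3% at 1.33 min to 51.0% at 2.50 min, and I count this loss equally for east and south-east. Then add what partner itself costs. Monday's reading of 54.3% at 1.33 min stands lower than Thursday's last reading, 58.2% at 80.0 s, which is nearly the same moment, and that comes to 3.8 percentage points for a charge of 16.8 mM. I call this the partner toll: the points of target lost at that moment per charge of partner added, read from two readings that each scatter by 1 point. Feeding partner keeps partner low, so I put south-east near Thursday's last reading and east above it by up to the toll, near 62.0%, with north behind.

The forecast differs from my reckoning: it names south-east as leader at 56%, with 50% for north and 47% for east, holding that “Feeding partner starves it early, as on Friday”.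

    starting material ⇌ tautomer (K = 1.60, k = 0.0244 s⁻¹)
    starting material + partner → isomer of the product A (k = 0.255 M⁻¹ s⁻¹)
    partner + tautomer → target (k = 389 M⁻¹ s⁻¹)
    target ⇌ isomer of the product B (K = 0.530, k = 0.00836 s⁻¹)

East ends at 66.8%, south-east at 61.3% and north at 58.8%, so east leads. At 2.00 min east holds 1.27% of isomer of the product A and south-east 9.08%. The lead of east over south-east, 5.5 points, is larger than the toll of 3.8 points. Scaled to the neighbour of north charged with 4.2 mM of partner, the toll comes to 0.95 points, and that flask ends with 0.711% of isomer of the product A.

All runs are calculated for an exercise, noise included.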